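X cannot pile up for longer than it lives.

    Q ⇌ X (K1 = 1.8, k1 = 0.0027 s⁻¹, Ea1 = 88.0 kJ mol⁻¹, ΔH1 = −26.0 kJ mol⁻¹)
    Q ⇌ J (K2 = 110, k2 = 1.4 × 10⁻⁴ s⁻¹, Ea2 = 83.0 kJ mol⁻¹, ΔH2 = 24.0 kJ mol⁻¹)
    X → L (k3 = 0.0027 s⁻¹, Ea3 = 79.0 kJ mol⁻¹)
    E ⇌ Q, rate k4*(cs4 - [Q]) while solid is left; crystals form when [Q] > cs4 (cs4 = 6.2 mM, k4 = 0.0040 s⁻¹)
    Q + X ⇌ Q.X, settled at all times (K5 = 54 M⁻¹, ΔH5 = −50.0 kJ mol⁻¹)
    (constants at 5 °C)

- epsilon: E 0.10 M; temperature −20 °C; time 2.0 h
- gamma: E 0.10 M; temperature 5 °C; time 2.0 h

1. which flask leads in share of X in all that became X or J or L ("all alike" within 1.5 percentage points) (epsilon / gamma / all alike)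
2. share of X in all that became X or J or L, epsilon
3. share of X in all that became X or J or L, gamma

- percentages count the E that a species holds: one Q.X counts as two
- X is meant together with its Q.X
- solid, in amounts per volume of the solution: E
- the list of constants is for 5 °C, to be carried to other temperatures by the activation energies and enthalpies
- at the start none of E is in solution
- what has only dissolved of E counts as not reacted
- in an amount of X, one Q.X counts as one X

1. Two times matter: the run time t, 2.0 h in both flasks, and the mean life τ of X in the flask.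

2. In epsilon, Q → X runs at 0.227 h⁻¹, far slower than dissolution at 14.4 h⁻¹, so [Q] stands near the solubility 6.2 mM and X is fed steadily. In gamma, Q → X at 9.72 h⁻¹ is nearer dissolution, so the solubility is my upper figure for [Q].

3. Free X goes on to L; Q.X does not. With K the constant of Q + X ⇌ Q.X and k the rate constant of X → L, τ = (1 + K[Q])/k. At −20 °C, K is 457 M⁻¹ and k is 0.333 h⁻¹. So τ is 11.5 h in epsilon and 8.24 min in gamma. This holding time is the mean life of X, Q.X counted, against X → L.

4. X and L both grow with the feed, so the feed divides out: with θ = t/τ, X/(X + L) = (1 − exp(−θ))/θ. I leave out the return of X to Q. J takes a part, which I set by the selectivity factor f, the forward constant of Q → X over the sum of the forward constants of Q → X and Q → J: 94.0% in epsilon, 95.1% in gamma.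

5. θ is 0.174 in epsilon and 14.6 in gamma. My shares are 86.3% for epsilon and 6.53% for gamma, so the leader is epsilon.

6. The forecast names epsilon, with 86.3% and 5.9%, the latter lower than mine. Its ground for epsilon: “Q stays near 6 mM, so about 73 % of X is held as Q.X, which protects it from step 3”.

The flask gives epsilon as leader, with 86.3% against 5.92%, as the forecast said. Epsilon left until 20.0 h still holds 57.6% of its charge as E, with Q at 6.10%. With the same τ, θ becomes 1.74, and the holding time gives a share of 44.5%. The flask reads 43.6%.

The numbers are those of an exercise; the run is a simulation.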